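## The problem

The target is a type B polyprenylated acylphloroglucinol built on a bicyclo[3.3.1]nonane. Ring A (C1–C2–C3–C4–C5–C9) is an enolised 1,3-diketone with a 3-hydroxybenzoyl group on C3. Ring B (C1–C9–C5–C6–C7–C8) is a cyclohexanone whose carbonyl C9 is the one-carbon bridge. Three of the four stereocentres are quaternary (C1, C5, C8), and C1 and C8 are adjacent. In ring B the C7 (E)-geranyl group is equatorial (exo), the C8 methyl axial and the C8 homoprenyl group equatorial.

Only C7 and C8 are independent. A C7 substituent can send a nucleophile to the opposite face of C8. The axial C8 methyl can then send an electrophile to the opposite face of C1. C5 follows from C1, because the C2–C3–C4 bridge must span ring B diaxially.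

Five trisubstituted alkenes exclude strong acid, hydrogenation and olefin metathesis, and they limit the use of electrophilic halogen. The non-enolisable 1,3-diketone at C1 can undergo retro-Claisen cleavage, and the acidic trione and the phenol are best unmasked last.

The feature used here is that C4, an oxygenated sp2 carbon, is bonded to C5, the alpha carbon of the C9 ketone, while C2 is a ketone on C1. A C1 acyl group at the ynone oxidation level (C2 carbonyl, C3≡C4) therefore lies axially over a C9=C5 enol ether, and ring A can be closed by forming C4–C5.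

## Retrosynthesis

**Unmasking and the C3–aroyl bond.** Target 37 is taken back to its O-methyl, O-silyl form 36. Cutting 36 between C3 and the aroyl carbonyl gives vinylogous ester 31 and acid chloride 34 (from 3-hydroxybenzoic acid 32 through 33). Making this cut last keeps the chelating trione and the phenol out of all organometallic steps. Carrying the aroyl ketone through ring closure would instead place a second electrophilic carbonyl beside the ynone. The forward step must deprotonate C3 selectively; with both bridgeheads quaternary, no other acidic site competes.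

**The C4 oxygen.** 31 is cut at C4–OMe to bromo enone 30. A bromide on C4 stores the oxidation level of the C4 oxygen. A C4–H enone would need a separate oxidation in the presence of five alkenes. The forward step is an addition–elimination by methoxide.

**C4–C5, the key cut.** 30 is opened to the monocyclic silyl enol ether 29, in which C1 carries the prenyl group and a 3-bromopropynoyl group. The neighbouring cut, C1–C2 with the tether on C5, would make the hindered carbon next to quaternary C8 the nucleophile and would leave a bridgehead C1 prenylation for later. Cutting C4–C5 puts the ring closure at the less hindered C5 and leaves the C1 quaternary centre to be made earlier, under control by C8. The precursor loses one ring and one stereocentre. The forward step must close 6-endo, not 5-exo.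

**Adjusting the tether.** 29 comes from ketone 28 by enol silylation at C5, the only enolisable position. 28 comes from silyl ynone 27 by silicon–bromine exchange, and 27 from carbinol 26 by oxidation. Bromination precedes silylation because N-bromosuccinimide would attack an enol ether.

**The C1 quaternary centre: two bonds in one operation.** 26 is cut at C1–C2 and at the CH2–CH bond of the C1 prenyl group, giving methylene ketone 22, alkenyl Grignard reagent 23 and ynal 24. Two simpler cuts were rejected. Deprotonating a C1-prenyl ketone would occur at C5, not at C1 beside the quaternary C8. Introducing the acyl carbon first and the prenyl group second would invert C1, because the second electrophile enters anti to the axial C8 methyl. Conjugate addition to 22 forms the C1 enolate regiospecifically with the prenyl group already present, so the aldehyde arrives second and from the required face.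

**C1 methylene and C8.** 22 comes from silyl enol ether 17 by a Mannich reaction and elimination. 17 is cut at the C8–homoprenyl bond to enone 14 and bromide 15. The cuprate must add anti to the C7 geranyl group, which places methyl cis and homoprenyl trans to geranyl as in the target.

**C5 prenyl, C8 methyl and C7.** 14 is cut at C5–prenyl to enone 11 and prenyl bromide 12. This alkylation is done at the enone stage because strong base cannot be used once the ynone is present. 11 comes from enone 9 by conjugate methylation and dehydrogenation. 9 is cut at C1=C8 (aldol condensation) and at C6–C7 (enamine Michael addition) to aldehyde 5 and methyl vinyl ketone 6 through keto aldehyde 7; this is where the absolute configuration at C7 is set. 5 comes from geranyl bromide 1 and imine 2, so the (E)-alkene of the geranyl group is bought, not made.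

## Roads not taken

**Alternative 1: epoxide-opening cyclisation of a symmetric bis(enol ether).** The cut is C1–C8. In the forward step a silyl triflate activates the trans-epoxide of the cyclohexadiene A1. One of the two diastereotopic enol ethers attacks C8 through C1 with inversion, and the C7 alkoxide caps the C9 oxocarbenium ion to give the oxygen-bridged ketal A2.
- Merits: the vicinal quaternary pair C1/C8 and ring B form in one stereospecific step. The absolute configuration comes from a catalytic asymmetric epoxidation. The C8 methyl and homoprenyl groups are taken directly from a terpene chain. On the C1–C8 problem this road is clearly better than the chosen plan, which needs a cuprate addition, a methylenation and a three-component coupling.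
- Weak points for this target: A2 has oxygen on C7 where the target has an (E)-geranyl group. Replacing C7–O by C7–C and then building a trisubstituted (E)-alkene late, beside other prenyl groups, is a serious liability. A2 also lacks the C2 oxygen, the C1 prenyl group (a bridgehead alkylation next to C8) and the aroyl group.
- Comparison: the chosen plan carries the geranyl group intact from step 1, and both bridgehead prenyl groups and both ring A oxidation levels are present when ring A closes, so only the C3 aroylation remains.

**Alternative 2: Diels–Alder construction of ring B.** The cuts are C5–C6 and C7–C8. The 2-silyloxydiene A3 adds acrolein A4 endo under a chiral oxazaborolidinium Lewis acid to give the ring B silyl enol ether A5.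
- Merits: ring B, C7 and the quaternary C8 arise in one catalytic asymmetric step. A5 is already the regiodefined C9=C1 enol ether, which the chosen plan has to engineer in steps 6 to 8. In convergence and in access to the C1 enolate this road is better.
- Weak points: the diene terminus that becomes C8 is fully substituted and carries a (Z)-substituent, so the s-cis conformer is strained and the cycloaddition is expected to be sluggish and sensitive to diene geometry. The C7 aldehyde of A5 is epimerisable. It must also be homologated by one carbon and then converted into a trisubstituted (E)-alkene, the same late geometry problem as in Alternative 1. Ring A is not addressed.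
- Comparison: the chosen plan has a longer ring B sequence, but it relays C7 to C8 by a cuprate addition of a well-precedented kind and never has to build the geranyl alkene.

**Alternative 3: alkylative dearomatisation and annulation.** The cuts are C5–C6 and C1–C8. Under aqueous CsOH with a Cinchona-derived ammonium salt, the phenolate of acylphloroglucinol A6 is C-alkylated by the acetoxymethyl enal A7 at the allylic carbon. It then adds through C1 to the disubstituted enal carbon to give the 7-formyl analogue A8.
- Merits: the whole bicyclic trione, with both prenyl groups and the aroyl group, is made in one step from an aromatic compound without protecting groups. If it works, this road is far shorter, and the chosen plan cannot match its step count.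
- Weak points: the second Michael addition must join a quaternary carbon to a β,β-disubstituted enal carbon, a much poorer acceptor than the unsubstituted enals for which this annulation is established, and it is reversible. The C8 configuration depends on the enal geometry. Enantiocontrol by ion pairing is uncertain. A8 still needs the formyl-to-geranyl conversion in the presence of the acidic trione and a free phenol.
- Comparison: the chosen plan forms each quaternary centre by a separate, precedented reaction with a defined stereochemical rationale.

Key step: step 12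

Remarks on the chemistry:
- Ring B locants of the target (C9 carbonyl, C1, C8, C7, C6, C5) are used for all monocyclic intermediates.
- Assumption: the (S)-diarylprolinol ether in step 2 shields the enamine face that leads to (S)-7, as the usual model predicts; if the sense is the reverse, the (R)-catalyst is used and nothing else changes.
- Assumption: compounds 14 to 28 are carried as mixtures at C5, and 26 also at the carbinol carbon; these centres become sp2 in 29 and 27.

## Route

Step 1
Reactants: 1 geranyl bromide; 2 N-ethylidene-2-methylpropan-2-amine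
Product: 5 (4E)-5,9-dimethyldeca-4,8-dienal, via lithiated imine 3 (not isolated), via alkylated tert-butylimine 4 (not isolated)
Conditions: 2, LiN(i-Pr)2, THF, −78 → 0 °C; 1, −78 → 23 °C; oxalic acid (aq), 23 °C
Reagents that add atoms: water, O
Why: Alkylation of a metalated aldimine with an allylic bromide proceeds by SN2 and keeps the (E)-alkene; mild acid hydrolysis of 4 frees the aldehyde without touching the trisubstituted alkenes.

Step 2
Reactants: 5 (4E)-5,9-dimethyldeca-4,8-dienal; 6 methyl vinyl ketone
Product: 7 (2S)-2-[(2E)-3,7-dimethylocta-2,6-dien-1-yl]-5-oxohexanal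
Conditions: 6 (1.5 equiv), (S)-2-[methoxy(diphenyl)methyl]pyrrolidine (5 mol %), ethyl 3,4-dihydroxybenzoate (20 mol %), neat, 4 °C
Reagents that add atoms: none
Why: Enamine-catalysed Michael addition of an α-unbranched aldehyde to a vinyl ketone; the diarylmethyl group shields one face of the E-enamine, so C7 should be set as (S), and the catechol activates the enone by hydrogen bonding.

Step 3
Reactants: 7 (2S)-2-geranyl-5-oxohexanal
Product: 9 (4S)-4-[(2E)-3,7-dimethylocta-2,6-dien-1-yl]cyclohex-2-en-1-one, via aldol adduct 8 (not isolated)
Conditions: LiOH, i-PrOH, 23 °C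
Reagents that add atoms: none
Why: Intramolecular aldol condensation, the second half of a Robinson annulation; only the methyl ketone enolate can close a six-membered ring onto the aldehyde, and mild hydroxide in 2-propanol is the usual way to dehydrate such adducts without racemising the centre that becomes the γ-carbon.

Step 4
Reactants: 9 (4S)-4-geranylcyclohex-2-en-1-one
Product: 11 (4S)-4-geranyl-3-methylcyclohex-2-en-1-one, via lithium enolate 10 (not isolated)
Conditions: Me2CuLi, Et2O, −78 °C; PhS(Cl)=N-t-Bu, THF, −78 → 23 °C
Reagents that add atoms: lithium dimethylcuprate, [Li+].C[Cu-]C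
Why: Gilman cuprate 1,4-addition gives enolate 10 regiospecifically, and N-tert-butylbenzenesulfinimidoyl chloride dehydrogenates enolates by attack at sulfur and syn-elimination, which here can only remove the C8 hydrogen; the sequence is a one-pot β-methylation of an enone, and C7 is not involved.

Step 5
Reactants: 11 (4S)-4-geranyl-3-methylcyclohex-2-en-1-one; 12 prenyl bromide
Product: 14 4-geranyl-3-methyl-6-(3-methylbut-2-en-1-yl)cyclohex-2-en-1-one (C4 as in 11; epimers at the prenyl-bearing carbon, trans expected to predominate), via lithium dienolate 13 (not isolated)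
Conditions: LiN(i-Pr)2, THF, −78 °C; 12, −78 → 0 °C
Reagents that add atoms: none
Why: Kinetic deprotonation of a cyclohexenone by a lithium amide takes place at the α′-carbon (C5), and the cross-conjugated dienolate is C-alkylated by the allylic bromide; the prenyl group is placed now because strong base cannot be used after the ynone is installed, and the new centre is later erased.

Step 6
Reactants: 14 4-geranyl-3-methyl-6-prenylcyclohex-2-en-1-one; 15 5-bromo-2-methylpent-2-ene
Product: 17 trimethylsilyl enol ether (C9=C1) of 4-geranyl-3-methyl-3-(4-methylpent-3-en-1-yl)-6-prenylcyclohexanone, homoprenyl trans and methyl cis to geranyl, via Grignard reagent 16 (not isolated)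
Conditions: 15, Mg, THF; 14, CuBr·SMe2 (20 mol %), Me3SiCl, THF, −78 → −40 °C; Et3N
Reagents that add atoms: chlorotrimethylsilane, C[Si](C)(C)Cl
Why: Copper-catalysed conjugate addition of a Grignard reagent, accelerated by Me3SiCl, forms the C8 quaternary centre; the C7 geranyl group is pseudoaxial (allylic strain with the C8 methyl), so the nucleophile adds to the opposite face, and the enolate is trapped as the regiodefined C9=C1 silyl enol ether.

Step 7
Reactants: 17 trimethylsilyl enol ether; 18 N,N-dimethylmethyleneiminium iodide (Eschenmoser's salt)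
Product: 22 4-geranyl-3-methyl-2-methylidene-3-(4-methylpent-3-en-1-yl)-6-prenylcyclohexan-1-one, via lithium enolate 19 (not isolated), via Mannich base 20 (not isolated), via ammonium iodide 21 (not isolated)
Conditions: MeLi, THF, 0 °C; 18, −78 → 23 °C; MeI, 23 °C; evaporate; DBU, CH2Cl2, 23 °C
Reagents that add atoms: none
Why: MeLi releases the regiodefined lithium enolate, which undergoes a Mannich reaction with the preformed iminium salt at C1; quaternisation and base-induced elimination give the α-methylene ketone, and DBU should also equilibrate C5 towards the equatorial epimer (prenyl cis to geranyl).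

Step 8
Reactants: 22 C1-methylene ketone; 23 (2-methylprop-1-en-1-yl)magnesium bromide; 24 3-(trimethylsilyl)prop-2-ynal
Product: 26 4-geranyl-2-[1-hydroxy-3-(trimethylsilyl)prop-2-yn-1-yl]-3-methyl-3-(4-methylpent-3-en-1-yl)-2,6-diprenylcyclohexan-1-one (C1 carbinol substituent cis to the C8 homoprenyl group, trans to geranyl; carbinol epimers), via magnesium enolate 25 (not isolated)
Conditions: 23, CuBr·SMe2 (20 mol %), THF, −78 °C; 24, −78 °C; AcOH, −78 °C
Reagents that add atoms: none
Why: Copper-catalysed 1,4-addition of the alkenyl Grignard reagent to the unhindered exocyclic enone completes the C1 prenyl group and forms the C1 enolate regiospecifically (tandem conjugate addition–aldol); the aldehyde should add axially to C1 on the face anti to the axial C8 methyl, which places the future C2 cis to the C8 homoprenyl group, and the cold acidic quench prevents retro-aldol cleavage.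

Step 9
Reactants: 26 aldol adduct
Product: 27 4-geranyl-3-methyl-3-(4-methylpent-3-en-1-yl)-2,6-diprenyl-2-[3-(trimethylsilyl)prop-2-ynoyl]cyclohexan-1-one
Conditions: Dess–Martin periodinane, NaHCO3, CH2Cl2, 0 → 23 °C
Reagents that add atoms: none
Why: Buffered Dess–Martin oxidation of a propargylic alcohol leaves the alkenes and the silyl alkyne untouched, and the quaternary C1 prevents enolisation of the new 1,3-diketone.

Step 10
Reactants: 27 silyl ynone
Product: 28 2-(3-bromoprop-2-ynoyl)-4-geranyl-3-methyl-3-(4-methylpent-3-en-1-yl)-2,6-diprenylcyclohexan-1-one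
Conditions: N-bromosuccinimide, AgNO3 (10 mol %), acetone, 0 °C, dark
Reagents that add atoms: N-bromosuccinimide, O=C1CCC(=O)N1Br
Why: Silver-catalysed halodesilylation: the silyl alkyne becomes a silver acetylide that takes bromine from N-bromosuccinimide, a path that should be much faster than ionic bromination of isolated alkenes in dry acetone in the dark; the step precedes enol silylation because an enol ether would be brominated.

Step 11
Reactants: 28 bromo ynone
Product: 29 tert-butyldimethylsilyl enol ether (C9=C5) of 28, the ring B enol ether carrying prenyl on C5 and prenyl plus 3-bromopropynoyl on C1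
Conditions: t-BuMe2SiOTf, i-Pr2NEt, CH2Cl2, −78 → 0 °C
Reagents that add atoms: tert-butyldimethylsilyl trifluoromethanesulfonate, CC(C)(C)[Si](C)(C)OS(=O)(=O)C(F)(F)F
Why: Soft enolisation: O-silylation of the C9 ketone and deprotonation at C5, the only enolisable position, give the tetrasubstituted enol ether from either C5 epimer; the hindered amine is chosen because it should not add to the bromo ynone.

Step 12
Reactants: 29 silyl enol ether
Product: 30 4-bromo-7-geranyl-8-methyl-8-(4-methylpent-3-en-1-yl)-1,5-diprenylbicyclo[3.3.1]non-3-ene-2,9-dione
Conditions: [(2-biphenylyl)(t-Bu)2PAu(NCMe)]SbF6 (5 mol %), acetone, H2O (2 equiv), 23 °C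
Reagents that add atoms: none
Why: The cationic complex of monovalent gold binds the C3≡C4 triple bond and the silyl enol ether attacks through C5 at C4 anti to the metal; the silyloxocarbenium ion then loses its silyl group to water and the C3–Au bond is protonated, which releases the catalyst and the enone. The closest known reaction type is the gold-catalysed carbocyclisation of cyclic silyl enol ethers onto tethered alkynes and 1-haloalkynes, which gives bridged bicyclic enones and vinyl halides. Ring A closes in the 6-endo-dig mode. The new stereocentre C5 is controlled by C1: the acyl tether reaches C5 only when it is axial, so C4 is delivered to the enol ether face cis to the tether and the C5 prenyl group ends equatorial. The step needs 6-endo attack to beat 5-exo attack; conjugation with the C2 carbonyl makes C4 the electrophilic alkyne carbon, and the bulky biaryl phosphine favours the endo mode. It also needs the enol ether to outrun the C1 prenyl alkene, which stands in a 1,6-enyne relationship to the alkyne; the enol ether is far more nucleophilic and is held over C4. The robust tert-butyldimethylsilyl group and the non-acidic medium limit premature protodesilylation to ketone 28.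

Step 13
Reactants: 30 bromo enone
Product: 31 7-geranyl-4-methoxy-8-methyl-8-(4-methylpent-3-en-1-yl)-1,5-diprenylbicyclo[3.3.1]non-3-ene-2,9-dione
Conditions: NaOMe, MeOH/THF, 0 → 23 °C
Reagents that add atoms: sodium methoxide, [Na+].[O-]C
Why: Addition–elimination (vinylogous acyl substitution) of methoxide at C4 of the β-bromo enone; both α-carbons of the ketones are quaternary, so no enolate chemistry interferes, and conjugate attack should be faster than attack at the hindered C2 and C9 carbonyls.

Step 14
Reactants: 32 3-hydroxybenzoic acid
Product: 33 tert-butyldimethylsilyl 3-[(tert-butyldimethylsilyl)oxy]benzoate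
Conditions: t-BuMe2SiCl (2.2 equiv), imidazole, DMF, 23 °C
Reagents that add atoms: tert-butyldimethylsilyl chloride, CC(C)(C)[Si](C)(C)Cl
Why: Imidazole-promoted silylation of both the phenol and the acid; no selectivity is needed because the silyl ester is the precursor of the acid chloride.

Step 15
Reactants: 33 bis-silyl derivative
Product: 34 3-[(tert-butyldimethylsilyl)oxy]benzoyl chloride
Conditions: (COCl)2, DMF (cat.), CH2Cl2, 0 → 23 °C
Reagents that add atoms: oxalyl chloride, O=C(Cl)C(=O)Cl
Why: Silyl esters are converted directly into acid chlorides by oxalyl chloride and catalytic DMF (Vilsmeier-type activation) under neutral conditions that leave the aryl silyl ether intact.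

Step 16
Reactants: 31 vinylogous ester; 34 3-[(tert-butyldimethylsilyl)oxy]benzoyl chloride
Product: 36 3-{3-[(tert-butyldimethylsilyl)oxy]benzoyl}-7-geranyl-4-methoxy-8-methyl-8-(4-methylpent-3-en-1-yl)-1,5-diprenylbicyclo[3.3.1]non-3-ene-2,9-dione, via C3-lithio species 35 (not isolated)
Conditions: lithium 2,2,6,6-tetramethylpiperidide, THF, −78 °C; 34, −78 → −40 °C
Reagents that add atoms: none
Why: Deprotonation of the vinylogous ester at C3 by a hindered lithium amide is the standard C3 functionalisation of this bicyclic system; with both bridgeheads quaternary there is no competing bridgehead lithiation, and the vinyllithium is C-acylated by the aroyl chloride.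

Step 17
Reactants: 36 protected target
Product: 37 (1S,5S,7R,8S)-7-[(2E)-3,7-dimethylocta-2,6-dien-1-yl]-4-hydroxy-3-(3-hydroxybenzoyl)-8-methyl-1,5-bis(3-methylbut-2-en-1-yl)-8-(4-methylpent-3-en-1-yl)bicyclo[3.3.1]non-3-ene-2,9-dione (CNP0285073.1)
Conditions: LiOH, 1,4-dioxane/H2O, 90 °C; HCl (aq)
Reagents that add atoms: lithium hydroxide, [Li+].[OH-]
Why: Hydroxide adds to C4 of the doubly activated β-methoxy enone and expels methoxide, and it also cleaves the aryl silyl ether; the product is held as its delocalised trione enolate until acidification, which should protect it from retro-Claisen cleavage.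

## Compound list

1 | geranyl bromide, (2E)-1-bromo-3,7-dimethylocta-2,6-diene | CC(C)=CCC/C(C)=C/CBr | starting material
2 | N-ethylidene-2-methylpropan-2-amine (acetaldehyde tert-butylimine) | CC=NC(C)(C)C | starting material
3 | lithium aza-enolate of 2 | C=C[N-]C(C)(C)C.[Li+] | intermediate (not isolated)
4 | N-[(4E)-5,9-dimethyldeca-4,8-dien-1-ylidene]-2-methylpropan-2-amine | CC(C)=CCC/C(C)=C/CCC=NC(C)(C)C | intermediate (not isolated)
5 | (4E)-5,9-dimethyldeca-4,8-dienal | CC(C)=CCC/C(C)=C/CCC=O | intermediate
6 | methyl vinyl ketone | CC(=O)C=C | starting material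
7 | (2S)-2-[(2E)-3,7-dimethylocta-2,6-dien-1-yl]-5-oxohexanal | CC(C)=CCC/C(C)=C/C[C@H](CCC(C)=O)C=O | intermediate
8 | (4S)-4-geranyl-3-hydroxycyclohexan-1-one (carbinol epimers) | CC(C)=CCC/C(C)=C/C[C@@H]1CCC(=O)CC1O | intermediate (not isolated)
9 | (4S)-4-geranylcyclohex-2-en-1-one | CC(C)=CCC/C(C)=C/C[C@@H]1CCC(=O)C=C1 | intermediate
10 | lithium enolate (C9=C1) of trans-4-geranyl-3-methylcyclohexanone | CC(C)=CCC/C(C)=C/C[C@@H]1CCC([O-])=C[C@H]1C.[Li+] | intermediate (not isolated)
11 | (4S)-4-geranyl-3-methylcyclohex-2-en-1-one | CC(C)=CCC/C(C)=C/C[C@@H]1CCC(=O)C=C1C | intermediate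
12 | prenyl bromide, 1-bromo-3-methylbut-2-ene | CC(C)=CCBr | starting material
13 | lithium cross-conjugated dienolate (C9=C5) of 11 | CC(C)=CCC/C(C)=C/C[C@@H]1CC=C([O-])C=C1C.[Li+] | intermediate (not isolated)
14 | 4-geranyl-3-methyl-6-prenylcyclohex-2-en-1-one (C4 as in 11; epimers at C6) | CC(C)=CCC/C(C)=C/C[C@@H]1CC(CC=C(C)C)C(=O)C=C1C | intermediate
15 | 5-bromo-2-methylpent-2-ene | CC(C)=CCCBr | starting material
16 | (4-methylpent-3-en-1-yl)magnesium bromide | CC(C)=CCC[Mg]Br | intermediate (not isolated)
17 | trimethylsilyl enol ether (C9=C1) of 4-geranyl-3-methyl-3-(4-methylpent-3-en-1-yl)-6-prenylcyclohexanone; homoprenyl trans, methyl cis to geranyl; C5 epimers | CC(C)=CCC/C(C)=C/C[C@@H]1CC(CC=C(C)C)C(O[Si](C)(C)C)=C[C@@]1(C)CCC=C(C)C | intermediate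
18 | N,N-dimethylmethyleneiminium iodide (Eschenmoser's salt) | C=[N+](C)C.[I-] | starting material
19 | lithium enolate (C9=C1) released from 17 | CC(C)=CCC/C(C)=C/C[C@@H]1CC(CC=C(C)C)C([O-])=C[C@@]1(C)CCC=C(C)C.[Li+] | intermediate (not isolated)
20 | C1 Mannich base, 2-[(dimethylamino)methyl] ketone (C1 and C5 epimers) | CC(C)=CCC/C(C)=C/C[C@@H]1CC(CC=C(C)C)C(=O)C(CN(C)C)[C@@]1(C)CCC=C(C)C | intermediate (not isolated)
21 | trimethylammonium iodide of 20 | CC(C)=CCC/C(C)=C/C[C@@H]1CC(CC=C(C)C)C(=O)C(C[N+](C)(C)C)[C@@]1(C)CCC=C(C)C.[I-] | intermediate (not isolated)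
22 | 4-geranyl-3-methyl-2-methylidene-3-(4-methylpent-3-en-1-yl)-6-prenylcyclohexan-1-one (C5 epimers) | CC(C)=CCC/C(C)=C/C[C@@H]1CC(CC=C(C)C)C(=O)C(=C)[C@@]1(C)CCC=C(C)C | intermediate
23 | (2-methylprop-1-en-1-yl)magnesium bromide | CC(C)=C[Mg]Br | starting material
24 | 3-(trimethylsilyl)prop-2-ynal | C[Si](C)(C)C#CC=O | starting material
25 | bromomagnesium enolate (C9=C1) with prenyl on C1 | CC(C)=CCC/C(C)=C/C[C@@H]1CC(CC=C(C)C)C(O[Mg]Br)=C(CC=C(C)C)[C@@]1(C)CCC=C(C)C | intermediate (not isolated)
26 | aldol adduct: C1 carries prenyl and 1-hydroxy-3-(trimethylsilyl)prop-2-ynyl, the latter cis to the C8 homoprenyl group (carbinol and C5 epimers) | CC(C)=CCC/C(C)=C/C[C@@H]1CC(CC=C(C)C)C(=O)[C@@](CC=C(C)C)(C(O)C#C[Si](C)(C)C)[C@@]1(C)CCC=C(C)C | intermediate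
27 | silyl ynone: C1 carries prenyl and 3-(trimethylsilyl)prop-2-ynoyl (C5 epimers) | CC(C)=CCC/C(C)=C/C[C@@H]1CC(CC=C(C)C)C(=O)[C@@](CC=C(C)C)(C(=O)C#C[Si](C)(C)C)[C@@]1(C)CCC=C(C)C | intermediate
28 | bromo ynone: C1 carries prenyl and 3-bromoprop-2-ynoyl (C5 epimers) | CC(C)=CCC/C(C)=C/C[C@@H]1CC(CC=C(C)C)C(=O)[C@@](CC=C(C)C)(C(=O)C#CBr)[C@@]1(C)CCC=C(C)C | intermediate
29 | tert-butyldimethylsilyl enol ether (C9=C5) of 28 | CC(C)=CCC/C(C)=C/C[C@@H]1CC(CC=C(C)C)=C(O[Si](C)(C)C(C)(C)C)[C@@](CC=C(C)C)(C(=O)C#CBr)[C@@]1(C)CCC=C(C)C | intermediate
30 | 4-bromo-7-geranyl-8-methyl-8-(4-methylpent-3-en-1-yl)-1,5-diprenylbicyclo[3.3.1]non-3-ene-2,9-dione | CC(C)=CCC/C(C)=C/C[C@@H]1C[C@]2(CC=C(C)C)C(=O)[C@@](CC=C(C)C)(C(=O)C=C2Br)[C@@]1(C)CCC=C(C)C | intermediate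
31 | 4-methoxy analogue of 30 | CC(C)=CCC/C(C)=C/C[C@@H]1C[C@]2(CC=C(C)C)C(=O)[C@@](CC=C(C)C)(C(=O)C=C2OC)[C@@]1(C)CCC=C(C)C | intermediate
32 | 3-hydroxybenzoic acid | OC(=O)c1cccc(O)c1 | starting material
33 | tert-butyldimethylsilyl 3-[(tert-butyldimethylsilyl)oxy]benzoate | CC(C)(C)[Si](C)(C)OC(=O)c1cccc(O[Si](C)(C)C(C)(C)C)c1 | intermediate
34 | 3-[(tert-butyldimethylsilyl)oxy]benzoyl chloride | CC(C)(C)[Si](C)(C)Oc1cccc(C(Cl)=O)c1 | intermediate
35 | C3-lithio derivative of 31 | CC(C)=CCC/C(C)=C/C[C@@H]1C[C@]2(CC=C(C)C)C(=O)[C@@](CC=C(C)C)(C(=O)C([Li])=C2OC)[C@@]1(C)CCC=C(C)C | intermediate (not isolated)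
36 | 3-{3-[(tert-butyldimethylsilyl)oxy]benzoyl} derivative of 31 | CC(C)=CCC/C(C)=C/C[C@@H]1C[C@]2(CC=C(C)C)C(=O)[C@@](CC=C(C)C)(C(=O)C(C(=O)c3cccc(O[Si](C)(C)C(C)(C)C)c3)=C2OC)[C@@]1(C)CCC=C(C)C | intermediate
37 | CNP0285073.1, (1S,5S,7R,8S)-7-geranyl-4-hydroxy-3-(3-hydroxybenzoyl)-8-methyl-8-(4-methylpent-3-en-1-yl)-1,5-diprenylbicyclo[3.3.1]non-3-ene-2,9-dione | CC(C)=CCC/C(C)=C/C[C@@H]1C[C@]2(CC=C(C)C)C(=O)[C@@](CC=C(C)C)(C(=O)C(C(=O)c3cccc(O)c3)=C2O)[C@@]1(C)CCC=C(C)C | target

## Step count and least certain steps

Total steps: 17 (15 in the main line, 2 for acid chloride 34). Longest linear sequence: 15 steps (steps 1 to 13, 16 and 17).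

**Step 12 (key step).**
- What may go wrong: closure in the 5-exo mode; cycloisomerisation through the C1 prenyl alkene in place of the enol ether; protodesilylation of the enol ether before cyclisation; or migration of bromine on the gold-bound alkyne. The substrate is far more crowded and more olefin-rich than the usual ones.
- Fallback (Effenberger cyclisation, forming C1–C2 and C4–C5 together): it sets out from 22. Copper-catalysed addition of 23 with t-BuMe2SiCl/HMPA trapping gives the tert-butyldimethylsilyl enol ether F1. Malonyl dichloride (Et2O, −20 → 23 °C) followed by KOH and BnEt3NCl gives the enolised bicyclic trione F2; acylation at C1 should again occur anti to the axial C8 methyl. Me3SiCHN2 then gives 31, where the route is rejoined. The regioisomeric methyl ether F3 formed alongside is hydrolysed back to F2 (LiOH) and recycled.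

**Step 8.**
- What may go wrong: the congested magnesium enolate may be protonated, or the adduct may revert by retro-aldol, because two adjacent quaternary carbons are being joined. Facial selectivity may also erode if the C5 prenyl group is axial.
- Fallback: it sets out from 22. The same conjugate addition is trapped with Me3SiCl to give the trimethylsilyl enol ether F4, which is isolated and used in a Mukaiyama aldol addition with 24 (BF3·OEt2, CH2Cl2, −78 °C). This comes back at 26.

**Step 10.**
- What may go wrong: electrophilic bromination of the five electron-rich alkenes may compete with halodesilylation of the electron-poor alkyne.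
- Fallback: it sets out from 22 and brings the bromine in with the three-carbon unit. 3-Bromoprop-2-ynal F5 is prepared fresh from commercial 3-bromoprop-2-yn-1-ol with MnO2 and used in place of 24 in the coupling of step 8. This gives the bromo alkynol F6, and Dess–Martin oxidation comes back at 28.

**Step 16.**
- What may go wrong: incomplete lithiation at the hindered C3, or addition of the vinyllithium to the product ketone.
- Fallback: it sets out from 31. The C3-lithio species is added to commercial 3-[(tert-butyldimethylsilyl)oxy]benzaldehyde to give the carbinol F7, and Dess–Martin oxidation comes back at 36.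

**Step 17.**
- What may go wrong: retro-Claisen opening of the trione or loss of the aroyl group in hot hydroxide.
- Fallback: it sets out from 36. Demethylation by SN2 attack of chloride at the methyl group (LiCl, DMSO, 120 °C) gives the silyl-protected trione F8, and HF·pyridine (THF, 0 °C) comes back at 37.

## Further compounds

F1 | step 12 | tert-butyldimethylsilyl enol ether (C9=C1) of 4-geranyl-3-methyl-3-(4-methylpent-3-en-1-yl)-2,6-diprenylcyclohexanone | CC(C)=CCC/C(C)=C/C[C@@H]1CC(CC=C(C)C)C(O[Si](C)(C)C(C)(C)C)=C(CC=C(C)C)[C@@]1(C)CCC=C(C)C
F2 | step 12 | 7-geranyl-4-hydroxy-8-methyl-8-(4-methylpent-3-en-1-yl)-1,5-diprenylbicyclo[3.3.1]non-3-ene-2,9-dione | CC(C)=CCC/C(C)=C/C[C@@H]1C[C@]2(CC=C(C)C)C(=O)[C@@](CC=C(C)C)(C(=O)C=C2O)[C@@]1(C)CCC=C(C)C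
F3 | step 12 | 2-methoxy regioisomer of 31 (methoxy on C2, ketone on C4) | CC(C)=CCC/C(C)=C/C[C@@H]1C[C@]2(CC=C(C)C)C(=O)[C@@](CC=C(C)C)(C(OC)=CC2=O)[C@@]1(C)CCC=C(C)C
F4 | step 8 | trimethylsilyl enol ether (C9=C1) of 4-geranyl-3-methyl-3-(4-methylpent-3-en-1-yl)-2,6-diprenylcyclohexanone | CC(C)=CCC/C(C)=C/C[C@@H]1CC(CC=C(C)C)C(O[Si](C)(C)C)=C(CC=C(C)C)[C@@]1(C)CCC=C(C)C
F5 | step 10 | 3-bromoprop-2-ynal | O=CC#CBr
F6 | step 10 | bromo alkynol: C1 carries prenyl and 3-bromo-1-hydroxyprop-2-ynyl | CC(C)=CCC/C(C)=C/C[C@@H]1CC(CC=C(C)C)C(=O)[C@@](CC=C(C)C)(C(O)C#CBr)[C@@]1(C)CCC=C(C)C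
F7 | step 16 | C3 carbinol: 3-{hydroxy[3-(tert-butyldimethylsilyloxy)phenyl]methyl} derivative of 31 | CC(C)=CCC/C(C)=C/C[C@@H]1C[C@]2(CC=C(C)C)C(=O)[C@@](CC=C(C)C)(C(=O)C(C(O)c3cccc(O[Si](C)(C)C(C)(C)C)c3)=C2OC)[C@@]1(C)CCC=C(C)C
F8 | step 17 | O-silyl target: 3-{3-[(tert-butyldimethylsilyl)oxy]benzoyl}-4-hydroxy trione | CC(C)=CCC/C(C)=C/C[C@@H]1C[C@]2(CC=C(C)C)C(=O)[C@@](CC=C(C)C)(C(=O)C(C(=O)c3cccc(O[Si](C)(C)C(C)(C)C)c3)=C2O)[C@@]1(C)CCC=C(C)C
A1 | alternative 1 | 1,5-dimethoxy-6-prenyl-6-(trans-2,3-epoxygeranyl)cyclohexa-1,4-diene | COC1=CCC=C(OC)C1(CC=C(C)C)C[C@H]1O[C@]1(C)CCC=C(C)C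
A2 | alternative 1 | oxygen-bridged (C7–O–C9) methyl ketal of 4-methoxy-8-methyl-8-(4-methylpent-3-en-1-yl)-5-prenylbicyclo[3.3.1]non-3-ene | O3[C@@H]1C[C@]2(CC=C(C)C)[C@@]3(OC)[C@@H](CC=C2OC)[C@@]1(C)CCC=C(C)C
A3 | alternative 2 | (5Z,7Z)-6-[(tert-butyldimethylsilyl)oxy]-2,8,12-trimethyltrideca-2,5,7,11-tetraene | CC(C)=CC/C=C(O[Si](C)(C)C(C)(C)C)/C=C(/C)CCC=C(C)C
A4 | alternative 2 | acrolein | C=CC=O
A5 | alternative 2 | 4-[(tert-butyldimethylsilyl)oxy]-2-methyl-2-(4-methylpent-3-en-1-yl)-5-prenylcyclohex-3-ene-1-carbaldehyde | O=C[C@@H]1C[C@H](CC=C(C)C)C(O[Si](C)(C)C(C)(C)C)=C[C@@]1(C)CCC=C(C)C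
A6 | alternative 3 | (3-hydroxyphenyl)[2,4,6-trihydroxy-3,5-bis(3-methylbut-2-en-1-yl)phenyl]methanone | CC(C)=CCc1c(O)c(CC=C(C)C)c(O)c(C(=O)c2cccc(O)c2)c1O
A7 | alternative 3 | (2E)-2-(acetoxymethyl)-3,7-dimethylocta-2,6-dienal | CC(C)=CCC/C(C)=C(\COC(C)=O)C=O
A8 | alternative 3 | 7-formyl analogue of the target | O=C[C@@H]1C[C@]2(CC=C(C)C)C(=O)[C@@](CC=C(C)C)(C(=O)C(C(=O)c3cccc(O)c3)=C2O)[C@@]1(C)CCC=C(C)C
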